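Ring numbering: C1 quaternary carbon, C2 ketone, C3 (CH3), C4 (OH), C5 (CO2H), C6 (CH3). The target is a constitutional isomer of farnesyl 3,5-dimethylorsellinate, so the six-membered ring is built flat and dearomatised last. The ring has a push–pull pattern: C5=C6 carries CO2H and CH3 (a but-2-ynoate), C1–C4 is a dimethylated chain oxygenated at C2 and C4 (a 1,3-bis(silyloxy)diene). One Diels–Alder/aromatisation of farnesyl but-2-ynoate with the acyclic diene from ethyl 2-methyl-3-oxopentanoate forms C4–C5 and C6–C1, completes the hexasubstituted ring and gathers all 25 carbons. A Pd-catalysed enantioselective O-to-C shift of the temporarily ester-bound farnesyl group then creates the C1 stereocentre and frees the acid.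

Key step: step 3

Assumption: the sense of induction in step 4 cannot be predicted with certainty for this nucleophile, so the ligand is used as whichever of its two commercial enantiomers proves to favour (R)-C1.

Step 1
Reactants: 1 (2E,6E)-farnesol; 2 but-2-ynoic acid
Product: 3 (2E,6E)-farnesyl but-2-ynoate
Conditions: DCC (1.1 equiv), DMAP (5 mol %), CH2Cl2, 0 °C to rt
Reagents that add atoms: none
Why: Steglich esterification, in which carbodiimide activation and DMAP acyl transfer acylate the primary allylic alcohol at low temperature without touching the alkyne or the E-alkenes; no stereocentre is formed.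

Step 2
Reactants: 4 ethyl 2-methyl-3-oxopentanoate
Product: 6 (3Z)-1-ethoxy-2-methyl-1,3-bis(trimethylsilyloxy)penta-1,3-diene, via ethyl 2-methyl-3-(trimethylsilyloxy)pent-2-enoate 5 (not isolated)
Conditions: TMSOTf (2.3 equiv), Et3N (3 equiv), Et2O, 0 °C to rt; ammonium salt layer separated, pentane extraction, used without chromatography
Reagents that add atoms: trimethylsilyl trifluoromethanesulfonate (TMSOTf), C[Si](C)(C)OS(=O)(=O)C(F)(F)F
Why: Soft enolisation (double O-silylation of a β-keto ester): TMSOTf silylates the ketone enol to 5, then activates the ester carbonyl so that Et3N removes a γ-proton and the second O-silylation gives the diene, whose (3Z) enol ether with the methyl group pointing outward is the expected thermodynamic geometry; no stereocentre is formed.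

Step 3
Reactants: 3 (2E,6E)-farnesyl but-2-ynoate; 6 (3Z)-1-ethoxy-2-methyl-1,3-bis(trimethylsilyloxy)penta-1,3-diene
Product: 9 (2E,6E)-farnesyl 2,4-dihydroxy-3,5,6-trimethylbenzoate, via (2E,6E)-farnesyl 6-ethoxy-2,3,5-trimethyl-4,6-bis(trimethylsilyloxy)cyclohexa-1,4-diene-1-carboxylate 7 (not isolated), via (2E,6E)-farnesyl 3,5,6-trimethyl-2,4-bis(trimethylsilyloxy)benzoate 8 (not isolated)
Conditions: 6 (2.5 equiv), neat, BHT (1 mol %), sealed tube, 130 °C; then 1 M aq. citric acid, THF, rt
Reagents that add atoms: none
Why: Normal-electron-demand Diels–Alder reaction: the HOMO of 6, raised by three oxygen donors, has its largest coefficient at the CH(CH3) terminus (future C1), which bonds to the electrophilic β-carbon of the ynoate (future C6), while the ketene-acetal carbon (future C4) bonds to the α-carbon (future C5) in a concerted, asynchronous transition state. The closest known reaction type is the thermal cycloaddition of 1-alkoxy-1,3-bis(silyloxy)-1,3-dienes with β-alkyl ynoates, a standard entry to resorcylate esters. The only ring, the six-membered carbocycle, is closed by an intermolecular [4π+2π] cycloaddition; adduct 7 then loses ethanol by 1,4-elimination (C4–OEt, C1–H) to give arene 8, and mild acid cleaves both aryl silyl ethers. The two stereocentres of 7 (C1, C4) are transient and vanish on aromatisation, so facial selectivity does not matter here. The step needs regioselectivity, which the matched push–pull polarisation of both partners secures (ester next to the ketene-acetal-derived oxygen). It also needs chemoselectivity, which holds because the ynoate is the only electron-poor π-bond and the three trisubstituted farnesyl alkenes are inert to an electron-rich diene.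

Step 4
Reactants: 9 (2E,6E)-farnesyl 2,4-dihydroxy-3,5,6-trimethylbenzoate
Product: 11 (3R)-3-[(2E,6E)-farnesyl]-6-hydroxy-2,3,5-trimethyl-4-oxocyclohexa-1,5-diene-1-carboxylic acid, via its dicaesium salt 10 (not isolated)
Conditions: Pd2(dba)3·CHCl3 (2.5 mol %), DACH-phenyl bisphosphine ligand [trans-N,N'-bis(2-diphenylphosphinobenzoyl)cyclohexane-1,2-diamine, 7.5 mol %; enantiomer chosen for (R)-11], Cs2CO3 (2.2 equiv), degassed 1,4-dioxane, 25–40 °C; then 0.5 M aq. HCl, 0 °C, to pH 3–4
Reagents that add atoms: none
Why: Proposed new method: Pd(0) should ionise the allylic ester of 9 (a resorcylate is a good leaving group) to a π-farnesyl-Pd cation and the aromatic carboxylate–phenolate, whose ring carbon C1 (ortho to the free C2 phenolate, para to the chelated C4–OH) attacks the unsubstituted allyl terminus, so that the linear (2E)-farnesyl group ends on carbon, the ring is dearomatised and the C2-symmetric ligand pocket chooses the face of the flat nucleophile and thereby sets (R)-C1; O-allylated by-products remain allylic electrophiles and are re-ionised, whereas the C-allylated product is withdrawn as its unreactive dianion 10, which drives the net isomerisation; the closest known reaction types are the Pd-catalysed asymmetric allylic dearomatisation of naphthols and phenols (Tsuji–Trost allylation of a prochiral carbon nucleophile), the linear-selective asymmetric prenylation and geranylation of oxindoles, and the base-mediated alkylative dearomatisation of polysubstituted resorcinols with allylic halides.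

Compound list
1 | (2E,6E)-farnesol | CC(C)=CCC/C(C)=C/CC/C(C)=C/CO | starting material
2 | but-2-ynoic acid (tetrolic acid) | CC#CC(=O)O | starting material
3 | (2E,6E)-farnesyl but-2-ynoate | CC(C)=CCC/C(C)=C/CC/C(C)=C/COC(=O)C#CC | intermediate
4 | ethyl 2-methyl-3-oxopentanoate (racemic) | CCC(=O)C(C)C(=O)OCC | starting material
5 | ethyl 2-methyl-3-(trimethylsilyloxy)pent-2-enoate (alkene geometry undefined, not isolated) | CCC(O[Si](C)(C)C)=C(C)C(=O)OCC | intermediate
6 | (3Z)-1-ethoxy-2-methyl-1,3-bis(trimethylsilyloxy)penta-1,3-diene (ketene acetal geometry undefined) | C/C=C(\O[Si](C)(C)C)C(C)=C(OCC)O[Si](C)(C)C | intermediate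
7 | (2E,6E)-farnesyl 6-ethoxy-2,3,5-trimethyl-4,6-bis(trimethylsilyloxy)cyclohexa-1,4-diene-1-carboxylate (Diels–Alder adduct, diastereomer mixture, not isolated) | CC(C)=CCC/C(C)=C/CC/C(C)=C/COC(=O)C1=C(C)C(C)C(O[Si](C)(C)C)=C(C)C1(OCC)O[Si](C)(C)C | intermediate
8 | (2E,6E)-farnesyl 3,5,6-trimethyl-2,4-bis(trimethylsilyloxy)benzoate (not isolated) | CC(C)=CCC/C(C)=C/CC/C(C)=C/COC(=O)c1c(C)c(C)c(O[Si](C)(C)C)c(C)c1O[Si](C)(C)C | intermediate
9 | (2E,6E)-farnesyl 2,4-dihydroxy-3,5,6-trimethylbenzoate (farnesyl 3,5-dimethylorsellinate) | CC(C)=CCC/C(C)=C/CC/C(C)=C/COC(=O)c1c(C)c(C)c(O)c(C)c1O | intermediate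
10 | dicaesium salt of 11 (carboxylate and vinylogous carboxylate, (R), not isolated) | CC(C)=CCC/C(C)=C/CC/C(C)=C/C[C@@]1(C)C(=O)C(C)=C([O-])C(C(=O)[O-])=C1C.[Cs+].[Cs+] | intermediate
11 | (3R)-3-[(2E,6E)-farnesyl]-6-hydroxy-2,3,5-trimethyl-4-oxocyclohexa-1,5-diene-1-carboxylic acid | CC(C)=CCC/C(C)=C/CC/C(C)=C/C[C@@]1(C)C(=O)C(C)=C(O)C(C(=O)O)=C1C | target

Total step count: 4. Longest linear sequence: 3 steps (1 → 3 → 4 or 2 → 3 → 4).

Steps most likely to fail

Step 4 (Proposed new method).
- What may go wrong:
  - The ambident nucleophile may react through the wrong atom. This could be oxygen, C3 between the two oxygens, or the carboxyl-bearing C5 with subsequent loss of CO2.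
  - The π-farnesyl-Pd species may undergo β-hydride elimination.
  - Syn/anti isomerisation may erode the 2E geometry.
  - Discrimination between the two ring faces may be poor.
- Fallback (known chemistry, from 9 back to 11):
  - The farnesyl ester of 9 is removed by standard Pd(0) allyl transfer to an amine (Pd(PPh3)4, morpholine, THF, rt) to give 3,5-dimethylorsellinic acid F1.
  - F1 is incubated with commercial (2E,6E)-farnesyl diphosphate, MgCl2 and a membrane preparation of a heterologously expressed fungal 3,5-dimethylorsellinate farnesyltransferase (AusN/Trt2 family) in pH 7.5 buffer at 30 °C.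
  - This is the native reaction of these enzymes. It places the farnesyl group on C1 and gives the (R)-acid 11 directly.

Step 3 (key step).
- What may go wrong: bond formation between a substituted diene terminus and a β-methyl ynoate may be slower than thermal decay of the diene. That decay can occur by silyl migration or by protodesilylation by the liberated ethanol.
- Fallback (from 1 and 6 back to 9), using an allene in place of the alkyne:
  - Farnesol 1 is esterified with commercial but-3-ynoic acid (DCC, cat. DMAP, CH2Cl2) to (2E,6E)-farnesyl but-3-ynoate F2.
  - The base isomerises F2 in the flask to (2E,6E)-farnesyl buta-2,3-dienoate F3.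
  - This far more reactive dienophile takes up diene 6 across its α,β-double bond in toluene at 25–60 °C. The orientation is the same and the same two ring bonds are formed, giving the 2-methylenecyclohexene adduct F4.
  - Acid work-up removes ethanol and both silyl groups. The exocyclic alkene moves into the ring under the drive of aromatisation, which gives 9.

Step 2.
- What may go wrong: the second silylation may stay incomplete, the ketene acetal may hydrolyse during isolation, or the enol ether may form with the methyl group pointing inward, which slows step 3.
- Fallback (from 4 back to 6):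
  - 4 is silylated once only (TMSCl, Et3N, rt) and 5 is isolated by distillation.
  - 5 is deprotonated at the γ-CH2 with LDA in THF at −78 °C, and the lithium dienolate is trapped on oxygen with TMSCl.
  - Hard kinetic enolisation thus replaces the amine/silyl triflate equilibrium. This fallback makes no compound outside the list (F0).

Further compounds
F1 | step 4 | 3,5-dimethylorsellinic acid (2,4-dihydroxy-3,5,6-trimethylbenzoic acid) | Cc1c(C)c(C(=O)O)c(O)c(C)c1O
F2 | step 3 | (2E,6E)-farnesyl but-3-ynoate | CC(C)=CCC/C(C)=C/CC/C(C)=C/COC(=O)CC#C
F3 | step 3 | (2E,6E)-farnesyl buta-2,3-dienoate | CC(C)=CCC/C(C)=C/CC/C(C)=C/COC(=O)C=C=C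
F4 | step 3 | (2E,6E)-farnesyl 6-ethoxy-3,5-dimethyl-2-methylidene-4,6-bis(trimethylsilyloxy)cyclohex-4-ene-1-carboxylate (diastereomer mixture) | CC(C)=CCC/C(C)=C/CC/C(C)=C/COC(=O)C1C(=C)C(C)C(O[Si](C)(C)C)=C(C)C1(OCC)O[Si](C)(C)C
F0 | step 2 | none | none
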